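(The readings are simulated with made-up constants; the scatter is artificial.)

Early times came first: in Thursday's run product stood at 9% by 2.50 h and at 19% by 30.0 h. I then asked which given numbers needed care. The capture agent did not: going from 11.4 mM to 23 mM took the last reading from 18% to 19%, against a scatter of 1.5 percentage points. Nor did the time: Sunday's run read 17% at 8.00 h and 18% at 30.0 h. The partner did, for going from 48 mM to 190 mM took the last reading from 13% to 29%. The dosing time needed care too, and it has to be held against the length of the productive window.

| flask | substrate | partner | capture agent | remark | time |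
|---|---|---|---|---|---|
| Sunday's | 38 mM | 95 mM | 11.4 mM | run made earlier |  |
| Saturday's | 38 mM | 48 mM | 11.4 mM | run made earlier |  |
| Monday's | 38 mM | 190 mM | 11.4 mM | run made earlier |  |
| Thursday's | 38 mM | 95 mM | 23 mM | run made earlier |  |
| autumn | 38 mM (in portions, 5, over 30 h) | 95.0 mM | 11.4 mM | first portion at the start, last at 30 h | 2.0 d |
| summer | 38 mM | 95.0 mM (fed, over 30 h) | 11.4 mM | all else is in the flask from the start; the feed brings no volume worth counting | 2.0 d |
| spring | 38 mM (fed, over 30 h) | 95.0 mM | 11.4 mM | all else is in the flask from the start; the feed brings no volume worth counting | 2.0 d |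
| dusk | 38 mM | 95.0 mM | 11.4 mM | everything together at the start | 2.0 d |

| run | time / h | product / % |
|---|---|---|
| Sunday's | 8.00 | 17 |
| Sunday's | 15.0 | 15 |
| Sunday's | 20.0 | 16 |
| Sunday's | 30.0 | 18 |
| Saturday's | 4.00 | 5 |
| Saturday's | 10.0 | 10 |
| Saturday's | 20.0 | 11 |
| Saturday's | 30.0 | 13 |
| Monday's | 8.00 | 24 |
| Monday's | 15.0 | 24 |
| Monday's | 20.0 | 29 |
| Monday's | 30.0 | 29 |
| Thursday's | 2.50 | 9 |
| Thursday's | 5.00 | 13 |
| Thursday's | 12.0 | 16 |
| Thursday's | 30.0 | 19 |

(scatter of a reading: 1.5 percentage points)

- steps that have been proposed: substrate <-> intermediate A; partner -> decomposed reagent; substrate + partner <-> intermediate B; substrate + partner -> product; capture agent + intermediate C -> trapped intermediate; partner + intermediate A <-> intermediate C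

* the flask with the highest amount of product, in percent of the substrate charged ("all alike" if they lie within 1.5 percentage points) (autumn / summer / spring / dusk / all alike)
* final product, as a percentage of the substrate charged, in autumn
* final product, as a percentage of the substrate charged, in summer
* final product, as a percentage of the substrate charged, in spring
* final product, as a percentage of the substrate charged, in dusk

So I defined the exposure time τ, the time product would need to reach its final reading at its opening rate. Thursday's readings give 5.28 h, a reading with its scatter. I took the stall to be the partner's decomposition, a clock running whether or not substrate is present. Since τ is shorter than the dosing time, spring's substrate meets a share τ/t_f of the exposure, 0.176, so I expected 3.17% from Sunday's final reading. In autumn, the portions spaced 7.50 h apart, each weighted by the partner surviving to its arrival, give a share of 0.263, so 4.73%. Dusk has Sunday's charges, so I expected Sunday's final reading, 18%. I took summer to keep the same partner exposure, so my reckoning put it level with dusk, provided the substrate waits unchanged.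

The forecast differed: it named summer at 22%, above dusk at 19%, with spring at 5% and autumn at 6%, holding that “Yield then tracks the partner exposure met by the substrate.”

Dusk gave the most: 16.7%, against 11.7% in summer, 5.03% in autumn and 3.68% in spring.

    substrate ⇌ intermediate A (K = 1.60, k = 0.170 h⁻¹)
    partner → decomposed reagent (k = 0.179 h⁻¹)
    substrate + partner ⇌ intermediate B (K = 489 M⁻¹, k = 0.827 M⁻¹ h⁻¹)
    substrate + partner → product (k = 0.739 M⁻¹ h⁻¹)
    capture agent + intermediate C → trapped intermediate (k = 2.83 M⁻¹ h⁻¹)
    partner + intermediate A ⇌ intermediate C (K = 3.50 M⁻¹, k = 1.24 M⁻¹ h⁻¹)

At 2.00 d summer held 28.0% as substrate and 45.3% as intermediate A. Measured against dusk, spring kept 0.220 where τ/t_f gave 0.176, and autumn kept 0.301 where its share gave 0.263.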